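Vitisinol B's seven-membered ring contains two adjacent carbons of resorcinol ring A, the ring also fused to the dihydrofuran. One is bonded to methine C8b, which carries the formylphenol ring E. The other, ortho to the ring A ether oxygen, is bonded to dihydrofuran carbon C8a. Excising this two-carbon arene edge contracts the core to a trans-2,3-diarylindan-1-one (C8a = carbonyl, C8b = α-carbon) and leaves ring A as a 3,5-dioxygenated benzyne. The key step inserts the aryne into the indanone C1–C2 bond, forming both aryl–carbon bonds and expanding five to seven. Benzyl Grignard addition, debenzylation and acid-mediated phenol-to-styrene cyclisation then build the dihydrofuran.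

Key step: step 7

Labels:
- Ring A is the resorcinol ring fused to both the dihydrofuran and the seven-membered ring.
- Ring B is the other resorcinol ring.
- Ring C is the seven-membered carbocycle.
- Ring D is the 4-hydroxyphenyl on C7b.
- Ring E is the 5-formyl-2-hydroxyphenyl on C8b.
- Ring F is the 4-hydroxyphenyl on C7a.
- C7a is the oxygen-bearing dihydrofuran carbon and C8a is its neighbour.
- C7b and C8b are the adjacent methines of ring C.
- The target has C7a (S), C8a (S), C7b (S) and C8b (R).

Assumption: step 2 is written for the bisphosphine enantiomer that delivers the (S)-indanone.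

Step 1
Reactants: 1 1-(benzyloxy)-4-ethynylbenzene; 2 3,5-bis(benzyloxy)benzaldehyde
Product: 4 racemic 1-[3,5-bis(benzyloxy)phenyl]-3-[4-(benzyloxy)phenyl]prop-2-yn-1-ol, via lithium acetylide 3 (not isolated)
Conditions: n-BuLi, THF, −78 °C; then 2, −78 → 0 °C; H2O quench
Reagents that add atoms: none
Why: 1,2-Addition of a lithium acetylide to an aromatic aldehyde is reliable, and the carbinol centre may stay racemic because the next step erases it.

Step 2
Reactants: 4 racemic propargylic alcohol
Product: 5 (S)-4,6-bis(benzyloxy)-3-[4-(benzyloxy)phenyl]indan-1-one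
Conditions: [Rh(OH)(cod)]2 (cat.), BINAP (cat., antipode giving the (S) product), THF, 60 °C
Reagents that add atoms: none
Why: Rhodium-catalysed asymmetric isomerisation of α-arylpropargyl alcohols to 3-substituted indanones (β-hydride elimination to the ynone, hydrorhodation, 1,4-rhodium shift to the ortho carbon of ring B, intramolecular 1,4-addition) builds the five-membered ring, and the chiral bisphosphine on rhodium sets C7b in the enantiodetermining conjugate addition.

Step 3
Reactants: 6 4-(benzyloxy)-3-bromobenzaldehyde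
Product: 7 2-[4-(benzyloxy)-3-bromophenyl]-1,3-dioxolane
Conditions: ethylene glycol, TsOH·H2O (cat.), toluene, reflux, Dean–Stark trap
Reagents that add atoms: ethylene glycol, OCCO
Why: Acid-catalysed acetalisation with azeotropic removal of water masks the aldehyde against the enolate, fluoride and Grignard steps that follow.

Step 4
Reactants: 5 (S)-3-arylindanone; 7 bromoaryl dioxolane
Product: 8 (2S,3S)-4,6-bis(benzyloxy)-2-[2-(benzyloxy)-5-(1,3-dioxolan-2-yl)phenyl]-3-[4-(benzyloxy)phenyl]indan-1-one
Conditions: Pd2(dba)3 (cat.), P(t-Bu)3·HBF4 (cat.), NaOt-Bu, toluene, 70 °C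
Reagents that add atoms: none
Why: Palladium-catalysed ketone α-arylation, known for 3-arylindan-1-ones, places ring E on the only enolisable carbon, and the alkoxide base equilibrates the new C2 centre to the trans arrangement dictated by the C3 aryl group.

Step 5
Reactants: 9 3,5-bis(benzyloxy)phenol
Product: 10 3,5-bis(benzyloxy)-2-bromophenol
Conditions: NBS, CH2Cl2, −78 → 0 °C
Reagents that add atoms: N-bromosuccinimide, O=C1CCC(=O)N1Br
Why: Electrophilic aromatic bromination should go ortho to the free hydroxyl because the other activated site is crowded between two benzyloxy groups.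

Step 6
Reactants: 10 3,5-bis(benzyloxy)-2-bromophenol
Product: 13 3,5-bis(benzyloxy)-2-(trimethylsilyl)phenyl trifluoromethanesulfonate, via aryl trimethylsilyl ether 11 (not isolated), via lithium silylphenoxide 12 (not isolated)
Conditions: HN(SiMe3)2, THF, 65 °C, concentrate; n-BuLi, THF, −100 → −78 °C; Tf2O, −78 → 0 °C
Reagents that add atoms: hexamethyldisilazane, C[Si](C)(C)N[Si](C)(C)C; trifluoromethanesulfonic anhydride, O=S(=O)(OS(=O)(=O)C(F)(F)F)C(F)(F)F
Why: This is the standard route to 2-silylaryl triflates, namely O-silylation, bromine–lithium exchange, retro-Brook migration of silicon from oxygen to the lithiated carbon and triflation of the phenoxide.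

Step 7
Reactants: 8 (2S,3S)-2,3-diarylindanone; 13 silylaryl triflate
Product: 16 (10R,11S)-1,3,6,8-tetrakis(benzyloxy)-10-[2-(benzyloxy)-5-(1,3-dioxolan-2-yl)phenyl]-11-[4-(benzyloxy)phenyl]-10,11-dihydro-5H-dibenzo[a,d][7]annulen-5-one, via benzyne 14 (not isolated), via cesium benzocyclobutenoxide 15 (not isolated)
Conditions: CsF, MeCN/toluene 1:1, 80 °C
Reagents that add atoms: none
Why: Fluoride releases benzyne 14 from 13 and generates the enolate of 8, whose α-carbon C8b attacks the aryne; the resulting aryl anion adds to the neighbouring carbonyl C8a to give benzocyclobutenoxide 15, which fragments across the former C1–C2 bond (aryne acyl-alkylation, a C–C σ-bond insertion known as a two-carbon ring expansion of cyclic β-keto esters and known for α-aryl ketones). The only ring closed directly is the transient four-membered ring (4-exo-trig attack of the aryl anion on C=O), and ring C arises not by end-to-end closure but by cleavage of the bond shared by the four- and five-membered rings of 15. Fragmentation is driven by release of cyclobutene strain and by a departing C8b carbanion that is benzhydrylic and conjugated with the new ortho carbonyl as an extended enolate. C7b is untouched, whereas C8b is re-created by protonation of that extended enolate and stays epimerisable through it in the basic medium, so it should settle trans to the C7b aryl group, which 1,3-allylic strain with the adjacent ring B benzyloxy group holds pseudo-axial. The step needs attack at the aryne carbon meta to oxygen, which the inductive distortion of a 3-alkoxyaryne by its flanking benzyloxy group secures, so that the acyl carbon ends ortho to the oxygen that later closes the dihydrofuran. It also needs carbonyl capture to outrun protonation of the aryl anion, which the aprotic medium and the carbonyl held three atoms away favour.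

Step 8
Reactants: 16 ring-expanded ketone; 17 4-(benzyloxy)benzyl chloride
Product: 20 4-(benzyloxy)-3-{(10R,11S)-1,3,6,8-tetrakis(benzyloxy)-5-[(E)-4-(benzyloxy)benzylidene]-11-[4-(benzyloxy)phenyl]-10,11-dihydro-5H-dibenzo[a,d][7]annulen-10-yl}benzaldehyde, via benzylic Grignard reagent 18 (not isolated), via tertiary carbinol 19 (not isolated)
Conditions: 17, Mg, THF, 0 °C; then 16, THF, 0 → 23 °C; then 2 M aq. HCl, THF, 23 °C
Reagents that add atoms: water, O
Why: Grignard 1,2-addition to a dibenzosuberone-type ketone gives a tertiary bis-benzylic carbinol that in the acidic work-up loses water by an E1 path through the ring A-stabilised cation while the dioxolane is hydrolysed, and neither the carbinol configuration nor the alkene geometry matters because both are erased in step 10.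

Step 9
Reactants: 20 heptabenzyl alkene aldehyde
Product: 21 4-hydroxy-3-{(10R,11S)-1,3,6,8-tetrahydroxy-5-[(E)-4-hydroxybenzylidene]-11-(4-hydroxyphenyl)-10,11-dihydro-5H-dibenzo[a,d][7]annulen-10-yl}benzaldehyde
Conditions: BCl3, C6HMe5, CH2Cl2, −78 °C; then THF/H2O
Reagents that add atoms: none
Why: Lewis-acid debenzylation of aryl benzyl ethers with pentamethylbenzene as non-basic cation scavenger proceeds at low temperature and spares the aldehyde and the trisubstituted alkene, both of which hydrogenolysis would endanger.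

Step 10
Reactants: 21 heptaphenol alkene aldehyde
Product: 22 vitisinol B
Conditions: TsOH·H2O, MeCN (high dilution), 40 °C, argon
Reagents that add atoms: none
Why: In this acid-catalysed intramolecular hydroalkoxylation of an o-hydroxystilbene, reversible protonation of the 4-hydroxystyryl double bond at C8a gives the ring F-stabilised cation (protonated p-quinone methide) at C7a, which the adjacent ring A hydroxyl captures in a 5-exo closure, the proton entering C8a on the convex face of the ring C boat fixed by the pseudo-axial C7b aryl group (H-8a cis to ring D) and the reversible C7a–O closure settling in the trans-2,3-diaryl arrangement.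

Compound list
1 | 1-(benzyloxy)-4-ethynylbenzene | C#Cc1ccc(OCc2ccccc2)cc1 | starting material
2 | 3,5-bis(benzyloxy)benzaldehyde | O=Cc1cc(OCc2ccccc2)cc(OCc2ccccc2)c1 | starting material
3 | lithium [4-(benzyloxy)phenyl]acetylide | [Li]C#Cc1ccc(OCc2ccccc2)cc1 | intermediate
4 | racemic 1-[3,5-bis(benzyloxy)phenyl]-3-[4-(benzyloxy)phenyl]prop-2-yn-1-ol | OC(C#Cc1ccc(OCc2ccccc2)cc1)c1cc(OCc2ccccc2)cc(OCc2ccccc2)c1 | intermediate
5 | (S)-4,6-bis(benzyloxy)-3-[4-(benzyloxy)phenyl]indan-1-one | C1C(=O)c2cc(OCc3ccccc3)cc(OCc3ccccc3)c2[C@@H]1c1ccc(OCc2ccccc2)cc1 | intermediate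
6 | 4-(benzyloxy)-3-bromobenzaldehyde | O=Cc1ccc(OCc2ccccc2)c(Br)c1 | starting material
7 | 2-[4-(benzyloxy)-3-bromophenyl]-1,3-dioxolane | Brc1cc(C2OCCO2)ccc1OCc1ccccc1 | intermediate
8 | (2S,3S)-trans-4,6-bis(benzyloxy)-2-[2-(benzyloxy)-5-(1,3-dioxolan-2-yl)phenyl]-3-[4-(benzyloxy)phenyl]indan-1-one | C1COC(O1)c1ccc(OCc2ccccc2)c([C@H]2C(=O)c3cc(OCc4ccccc4)cc(OCc4ccccc4)c3[C@@H]2c2ccc(OCc3ccccc3)cc2)c1 | intermediate
9 | 3,5-bis(benzyloxy)phenol | Oc1cc(OCc2ccccc2)cc(OCc2ccccc2)c1 | starting material
10 | 3,5-bis(benzyloxy)-2-bromophenol | Oc1cc(OCc2ccccc2)cc(OCc2ccccc2)c1Br | intermediate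
11 | [3,5-bis(benzyloxy)-2-bromophenoxy]trimethylsilane | C[Si](C)(C)Oc1cc(OCc2ccccc2)cc(OCc2ccccc2)c1Br | intermediate
12 | lithium 3,5-bis(benzyloxy)-2-(trimethylsilyl)phenoxide | [Li+].[O-]c1cc(OCc2ccccc2)cc(OCc2ccccc2)c1[Si](C)(C)C | intermediate
13 | 3,5-bis(benzyloxy)-2-(trimethylsilyl)phenyl trifluoromethanesulfonate | C[Si](C)(C)c1c(OCc2ccccc2)cc(OCc2ccccc2)cc1OS(=O)(=O)C(F)(F)F | intermediate
14 | 3,5-bis(benzyloxy)benzyne (1,2-didehydro-3,5-bis(benzyloxy)benzene) | C1#CC(OCc2ccccc2)=CC(OCc2ccccc2)=C1 | intermediate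
15 | cesium benzocyclobutenoxide, cis-fused to the indane, aryne carbons added anti to ring D | [Cs+].C1COC(O1)c1ccc(OCc2ccccc2)c([C@]23c4cc(OCc5ccccc5)cc(OCc5ccccc5)c4[C@@]2([O-])c2cc(OCc4ccccc4)cc(OCc4ccccc4)c2[C@@H]3c2ccc(OCc3ccccc3)cc2)c1 | intermediate
16 | (10R,11S)-1,3,6,8-tetrakis(benzyloxy)-10-[2-(benzyloxy)-5-(1,3-dioxolan-2-yl)phenyl]-11-[4-(benzyloxy)phenyl]-10,11-dihydro-5H-dibenzo[a,d][7]annulen-5-one (rings D and E trans) | C1COC(O1)c1ccc(OCc2ccccc2)c([C@H]2c3cc(OCc4ccccc4)cc(OCc4ccccc4)c3C(=O)c3cc(OCc4ccccc4)cc(OCc4ccccc4)c3[C@@H]2c2ccc(OCc3ccccc3)cc2)c1 | intermediate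
17 | 4-(benzyloxy)benzyl chloride | ClCc1ccc(OCc2ccccc2)cc1 | starting material
18 | 4-(benzyloxy)benzylmagnesium chloride | Cl[Mg]Cc1ccc(OCc2ccccc2)cc1 | intermediate
19 | tertiary carbinol from 16 (formed as its chloromagnesium alkoxide), 5-[4-(benzyloxy)benzyl]-5-ol drawn with the benzyl group cis to ring D, configuration at C5 of no consequence | C1COC(O1)c1ccc(OCc2ccccc2)c([C@H]2c3cc(OCc4ccccc4)cc(OCc4ccccc4)c3[C@](O)(Cc3ccc(OCc4ccccc4)cc3)c3cc(OCc4ccccc4)cc(OCc4ccccc4)c3[C@@H]2c2ccc(OCc3ccccc3)cc2)c1 | intermediate
20 | heptabenzyl (E)-benzylidene aldehyde, (10R,11S), ring F drawn away from ring A, alkene geometry of no consequence | O=Cc1ccc(OCc2ccccc2)c([C@H]2c3cc(OCc4ccccc4)cc(OCc4ccccc4)c3/C(=C/c3ccc(OCc4ccccc4)cc3)c3cc(OCc4ccccc4)cc(OCc4ccccc4)c3[C@@H]2c2ccc(OCc3ccccc3)cc2)c1 | intermediate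
21 | heptaphenol (E)-benzylidene aldehyde, (10R,11S) | O=Cc1ccc(O)c([C@H]2c3cc(O)cc(O)c3/C(=C/c3ccc(O)cc3)c3cc(O)cc(O)c3[C@@H]2c2ccc(O)cc2)c1 | intermediate
22 | vitisinol B, C7a (S), C8a (S), C7b (S), C8b (R) | O=Cc1ccc(O)c([C@H]2c3cc(O)cc4c3[C@H](c3cc(O)cc(O)c3[C@@H]2c2ccc(O)cc2)[C@@H](c2ccc(O)cc2)O4)c1 | target

Total step count: 10. Longest linear sequence: 7 (steps 1, 2, 4, 7, 8, 9, 10).

Steps most likely to fail

Step 7. The fully substituted enolate carbon, flanked by rings D and E, may be too hindered to intercept the short-lived aryne. The aryl anion may also be protonated before it reaches the carbonyl, so that the sequence stops at plain α-arylation. Protonation of the extended enolate may be poorly face-selective.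

The fallback separates bond formation from fragmentation and works without proton sources. It sets out from 8 and 10 and returns at 16.
- Compound 8 is silylated (TBSOTf, Et3N, CH2Cl2) to the tert-butyldimethylsilyl enol ether F1.
- Compound 10 is triflated (Tf2O, pyridine) to the 2-bromoaryl triflate F2.
- n-BuLi is added to F1 and F2 in toluene at −78 °C. Bromine–lithium exchange and loss of lithium triflate release the same benzyne 14.
- [2+2] cycloaddition of 14 with the electron-rich enol ether, under the same regiochemical bias, should give the benzocyclobutenol silyl ether F3. Both aryl–carbon bonds still form in one operation.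
- n-Bu4NF in THF then unmasks the alkoxide, which fragments to 16.

Step 10. Protonation may favour the exocyclic alkene carbon (C7a) and park the material as the long-lived C8a cation, which the ring E phenol can capture transannularly. Acid may also promote condensation between the aldehyde and the resorcinol rings, or deliver the proton to C8a with poor facial selectivity.

The fallback sets H-8a by a kinetic syn addition instead of a reversible protonation. It sets out from 19, isolated by quenching step 8 with aq. NH4Cl, and returns at 22.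
- Dehydration with retention of the acetal (PPTS, 4 Å molecular sieves, toluene, 60 °C) gives the benzylidene acetal F4.
- Hydroboration–oxidation (BH3·SMe2, THF; then NaBO3·4H2O) on the convex face places boron on the less substituted C7a and hydrogen on C8a, giving the secondary carbinol F5.
- BCl3/C6HMe5 at −78 °C followed by aqueous acid removes the benzyl groups and the dioxolane to give the octahydroxy aldehyde F6.
- F6 ionises at C7a to the p-quinone methide and closes with the ring A phenol to the trans-dihydrofuran of 22.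

Step 2. The cascade may stall at the chalcone stage if the 1,4-rhodium shift next to a benzyloxy group is slow. The enantioselectivity of the conjugate addition to a β-aryl enone may also be insufficient.

The fallback pre-installs the metal site as a halide. It sets out from 2 and 3 and returns at 5.
- NBS bromination of 2 gives the 3,5-bis(benzyloxy)-2-bromobenzaldehyde F7.
- Addition of acetylide 3 gives the bromo propargylic alcohol F8.
- Ruthenium-catalysed redox isomerisation (RuCl(indenyl)(PPh3)2, In(OTf)3, camphorsulfonic acid, THF, reflux) gives the (E)-2'-bromochalcone F9.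
- An asymmetric reductive Heck cyclisation (Pd(OAc)2, (R)-3,5-Xyl-MeOBIPHEP, HCO2Na, DMF, 100 °C) gives 5.

Further compounds
F1 | step 7 | tert-butyldimethylsilyl enol ether of 8 (1-silyloxy-2,3-diaryl-1H-indene, C7b unchanged) | C1COC(O1)c1ccc(OCc2ccccc2)c(C2=C(O[Si](C)(C)C(C)(C)C)c3cc(OCc4ccccc4)cc(OCc4ccccc4)c3[C@@H]2c2ccc(OCc3ccccc3)cc2)c1
F2 | step 7 | 3,5-bis(benzyloxy)-2-bromophenyl trifluoromethanesulfonate | O=S(=O)(Oc1cc(OCc2ccccc2)cc(OCc2ccccc2)c1Br)C(F)(F)F
F3 | step 7 | benzocyclobutenol tert-butyldimethylsilyl ether (silyl ether of the alcohol of 15) | C1COC(O1)c1ccc(OCc2ccccc2)c([C@]23c4cc(OCc5ccccc5)cc(OCc5ccccc5)c4[C@@]2(O[Si](C)(C)C(C)(C)C)c2cc(OCc4ccccc4)cc(OCc4ccccc4)c2[C@@H]3c2ccc(OCc3ccccc3)cc2)c1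
F4 | step 10 | (E)-benzylidene compound with the dioxolane retained | C1COC(O1)c1ccc(OCc2ccccc2)c([C@H]2c3cc(OCc4ccccc4)cc(OCc4ccccc4)c3/C(=C/c3ccc(OCc4ccccc4)cc3)c3cc(OCc4ccccc4)cc(OCc4ccccc4)c3[C@@H]2c2ccc(OCc3ccccc3)cc2)c1
F5 | step 10 | secondary C7a carbinol with H-8a cis to ring D, heptabenzyl ether and dioxolane | C1COC(O1)c1ccc(OCc2ccccc2)c([C@H]2c3cc(OCc4ccccc4)cc(OCc4ccccc4)c3[C@H](c3cc(OCc4ccccc4)cc(OCc4ccccc4)c3[C@@H]2c2ccc(OCc3ccccc3)cc2)[C@@H](c2ccc(OCc3ccccc3)cc2)O)c1
F6 | step 10 | fully deprotected C7a carbinol aldehyde | O=Cc1ccc(O)c([C@H]2c3cc(O)cc(O)c3[C@H](c3cc(O)cc(O)c3[C@@H]2c2ccc(O)cc2)[C@@H](c2ccc(O)cc2)O)c1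
F7 | step 2 | 3,5-bis(benzyloxy)-2-bromobenzaldehyde | O=Cc1cc(OCc2ccccc2)cc(OCc2ccccc2)c1Br
F8 | step 2 | racemic 1-[3,5-bis(benzyloxy)-2-bromophenyl]-3-[4-(benzyloxy)phenyl]prop-2-yn-1-ol | OC(C#Cc1ccc(OCc2ccccc2)cc1)c1cc(OCc2ccccc2)cc(OCc2ccccc2)c1Br
F9 | step 2 | (E)-1-[3,5-bis(benzyloxy)-2-bromophenyl]-3-[4-(benzyloxy)phenyl]prop-2-en-1-one | O=C(/C=C/c1ccc(OCc2ccccc2)cc1)c1cc(OCc2ccccc2)cc(OCc2ccccc2)c1Br
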